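Readings and results are calculated for an exercise.

The summer run has used 44.0% of its electrophile at 1.00 h, and I look for the number behind that reading before I reckon the flask.

common to all: nucleophile 1.98 M
- dawn: electrophile 1.1 M; free base 0.17 M; run made earlier
- dusk: electrophile 1.1 M; free base 0.66 M; run made earlier
- summer: electrophile 2.2 M; free base 0.33 M; run made earlier
- flask: electrophile 1.1 M; free base 0.330 M; time 4.0 h

- dawn (time / h: electrophile / %, target / %): 0.200: 40, 60; 0.333: 28, 62; 0.667: 23, 71; 1.33: 17, 65; 2.50: 25, 60
- dusk (time / h: electrophile / %, target / %): 0.200: 39, 58; 0.333: 33, 65; 0.667: 21, 69; 1.33: 22, 65; 2.50: 24, 62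
- summer (time / h: electrophile / %, target / %): 0.200: 60, 42; 0.667: 57, 41; 1.00: 56, 41; 1.50: 53, 42; 2.50: 51, 39

(readings scatter by 1.5 percentage points)

- what was read earlier has a scatter of 1.5 percentage points, one standard deviation
- the earlier runs do not show how much of nucleophile is bound; that part of a forecast is a guess

* part of the electrophile that has reacted at 4.0 h
* share of the unused nucleophile that is free and not bound as protonated nucleophile, at 4.0 h

I suppose that each electrophile reacting costs 2 nucleophile: one makes target, one ends as protonated nucleophile. With A and B the charged electrophile and nucleophile, this is a limiting-reagent count: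

R = B / (2 A) = 90.0% for the flask

I call R the reach, the share of the electrophile that the charged nucleophile can pay for at that price. For the summer run R is 45.0%, close to its reading. But for the dawn and dusk runs R is 90.0%, while their last readings leave 25% and 24% of the electrophile, so they have used about 75.5%. One number is not enough, so I take c, the share reacted at 4.0 h, from those readings, though they stop at 2.50 h. They lie 1 percentage point apart, with a scatter of 1.5 points, although the free base goes from 0.17 M to 0.66 M, so I keep free base out of the count, though these readings do not show how much nucleophile is bound. Then the free share of the unused nucleophile is: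

f = (R − c) / (R − c/2) = 27.8%

The forecast says 75% and 56%, adding of the second: “This is a guess, since base partitioning is unobserved.” Its c stands near mine, but my f is lower than its share.

The flask gives 78.6% and 16.4%.

    nucleophile + acid set free ⇌ protonated nucleophile, settled at all times (K = 344 M⁻¹)
    electrophile + acid set free → side product (k = 0.818 M⁻¹ h⁻¹)
    acid set free + free base ⇌ salt of the base (K = 52000 M⁻¹, k = 6.95 M⁻¹ h⁻¹)
    electrophile + nucleophile ⇌ acid set free + target (K = 0.260, k = 4.22 M⁻¹ h⁻¹)
    nucleophile + target → over-reaction product (k = 0.442 M⁻¹ h⁻¹)

At 4.00 h the flask holds more protonated nucleophile, 0.731 M, than free nucleophile, 0.144 M. With the flask's own c, f comes to 22.5%, still above the 16.4% it has. The neighbour charged with 1.2 M of nucleophile has a reach of 54.5%, and 57.1% of its electrophile has reacted at 4.00 h.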